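**Retrosynthetic overview**
- The enone is made last by oxidative 1,3-transposition of a tertiary allylic alcohol. That alcohol comes from 1,2-addition of an alkylcerium (benzoxepane half, fragment A) to a bicyclic enone (hydroazulenone half, fragment B).
- Fragment B: the seven-membered carbocycle is closed by ring-closing metathesis (RCM) of a cis-1,2-disubstituted cyclopentane diene. The cyclopentane comes from (R)-linalool by RCM, hydroxyl-directed epoxidation, nitrile-anion epoxide opening, methylenation and hydroboration/Suzuki coupling.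
- Fragment A: oxepane and cyclohexanone close together in an epoxonium cascade of a Shi diepoxide ended by an enol silane; MeMgBr then sets the tertiary carbinol.
- Ring order: cyclopentene, then cycloheptene (fragment B); oxepane and cyclohexane in one step (fragment A); no ring is formed after the union.

Assumption: (R)-(−)-linalool of ≥95% ee and the D-fructose-derived Shi ketone are bought; the carbinol epimers formed in steps 18 and 21 are carried as mixtures because both centres are destroyed later.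

**Fragment A (steps 1–9)**

Step 1
Reactants: 1 dimethyl (2-oxopropyl)phosphonate; 2 geranyl bromide, (2E)-1-bromo-3,7-dimethylocta-2,6-diene
Product: 4 dimethyl [(5E)-6,10-dimethyl-2-oxoundeca-5,9-dien-1-yl]phosphonate, via phosphonate dianion 3 (not isolated)
Conditions: NaH, THF, 0 °C; n-BuLi, 0 °C; 2, 0 °C → rt; then H2O
Reagents that add atoms: sodium hydride, [Na+].[H-]; n-butyllithium, [Li]CCCC (both only as counter-ions of 3)
Why: γ-Alkylation of a β-ketophosphonate 1,3-dianion: the more basic terminal carbanion displaces the primary allylic bromide by SN2, the E-alkene is untouched and no stereocentre is formed.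

Step 2
Reactants: 4 dimethyl [(5E)-6,10-dimethyl-2-oxoundeca-5,9-dien-1-yl]phosphonate; 5 (benzyloxy)acetaldehyde
Product: 6 (2E,7E)-1-(benzyloxy)-8,12-dimethyltrideca-2,7,11-trien-4-one
Conditions: LiCl, i-Pr2NEt, MeCN, rt
Reagents that add atoms: none
Why: Masamune–Roush Horner–Wadsworth–Emmons olefination gives the E-enone under a mild base that the α-alkoxy aldehyde tolerates; no stereocentre is formed.

Step 3
Reactants: 6 (2E,7E)-1-(benzyloxy)-8,12-dimethyltrideca-2,7,11-trien-4-one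
Product: 7 (2E)-1-(benzyloxy)-6-[(2R,3R)-3-{2-[(2R)-3,3-dimethyloxiran-2-yl]ethyl}-3-methyloxiran-2-yl]hex-2-en-4-one
Conditions: D-fructose-derived Shi ketone (0.6 equiv), KHSO5 (as 2KHSO5·KHSO4·K2SO4), K2CO3, Bu4NHSO4, MeCN/CH2(OMe)2/aq. Na2B4O7 buffer pH 10.5, 0 °C
Reagents that add atoms: potassium peroxymonosulfate, [K+].[O-]S(=O)(=O)OO
Why: Shi asymmetric epoxidation: the chiral dioxirane epoxidises both electron-rich trisubstituted alkenes through the spiro transition state, which with the D-fructose ketone gives R at all three new centres, while the electron-poor enone alkene is left.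

Step 4
Reactants: 7 (2E)-1-(benzyloxy)-6-[(2R,3R)-3-{2-[(2R)-3,3-dimethyloxiran-2-yl]ethyl}-3-methyloxiran-2-yl]hex-2-en-4-one
Product: 8 triethyl{[(3Z)-6-(benzyloxy)-1-[(2R,3R)-3-{2-[(2R)-3,3-dimethyloxiran-2-yl]ethyl}-3-methyloxiran-2-yl]hex-3-en-3-yl]oxy}silane
Conditions: Et3SiH, RhCl(PPh3)3 (2 mol%), toluene, 50 °C; filtered through Florisil and used directly
Reagents that add atoms: triethylsilane, CC[SiH](CC)CC
Why: Rhodium-catalysed conjugate (1,4-) hydrosilylation of the s-cis enone gives the regiodefined (Z)-silyl enol ether, which fixes the nucleophilic carbon for the next step; no stereocentre is formed.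

Step 5
Reactants: 8 triethyl{[(3Z)-6-(benzyloxy)-1-[(2R,3R)-3-{2-[(2R)-3,3-dimethyloxiran-2-yl]ethyl}-3-methyloxiran-2-yl]hex-3-en-3-yl]oxy}silane
Product: 9 (3R,5aR,6R,9aR)-6-[2-(benzyloxy)ethyl]-2,2,5a-trimethyl-3-[(triethylsilyl)oxy]octahydro-1-benzoxepin-7(2H)-one
Conditions: Et3SiOTf (0.3 equiv), 2,6-di-tert-butyl-4-methylpyridine, CH2Cl2, −78 °C; aq. NaHCO3
Reagents that add atoms: none
Why: Silyl-triflate-initiated epoxonium cascade (tandem oxa-/carbacyclisation): the internal epoxide oxygen opens the silylated terminal epoxide at its tertiary carbon, and the enol silane opens the resulting epoxonium at the methyl-bearing carbon through a chair, so C-3 and C-9a keep the epoxide configurations, C-5a is inverted to give the trans ring fusion, the C-6 chain is equatorial (also the thermodynamic epimer next to the ketone), and the silyl triflate is regenerated.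

Step 6
Reactants: 9 (3R,5aR,6R,9aR)-6-[2-(benzyloxy)ethyl]-2,2,5a-trimethyl-3-[(triethylsilyl)oxy]octahydro-1-benzoxepin-7(2H)-one
Product: 10 (3R,5aR,6R,7S,9aR)-6-[2-(benzyloxy)ethyl]-2,2,5a,7-tetramethyl-3-[(triethylsilyl)oxy]decahydro-1-benzoxepin-7-ol
Conditions: MeMgBr, Et2O/toluene, −78 → 0 °C; then H2O
Reagents that add atoms: methylmagnesium bromide, C[Mg]Br
Why: Grignard 1,2-addition: the axial face of the ketone is blocked by the syn-axial C-5a methyl, so the methyl group enters equatorially and gives the axial (7S) tertiary alcohol.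

Step 7
Reactants: 10 (3R,5aR,6R,7S,9aR)-6-[2-(benzyloxy)ethyl]-2,2,5a,7-tetramethyl-3-[(triethylsilyl)oxy]decahydro-1-benzoxepin-7-ol
Product: 11 {[(3R,5aR,6R,7S,9aR)-6-[2-(benzyloxy)ethyl]-2,2,5a,7-tetramethyldecahydro-1-benzoxepine-3,7-diyl]bis(oxy)}bis(triethylsilane)
Conditions: Et3SiOTf, 2,6-lutidine, CH2Cl2, 0 °C → rt
Reagents that add atoms: triethylsilyl trifluoromethanesulfonate, CC[Si](CC)(CC)OS(=O)(=O)C(F)(F)F
Why: Silyl triflate silylation masks the hindered tertiary alcohol, which would otherwise close a tetrahydrofuran onto the activated side chain in steps 9 and 21.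

Step 8
Reactants: 11 {[(3R,5aR,6R,7S,9aR)-6-[2-(benzyloxy)ethyl]-2,2,5a,7-tetramethyldecahydro-1-benzoxepine-3,7-diyl]bis(oxy)}bis(triethylsilane)
Product: 12 2-[(3R,5aR,6R,7S,9aR)-2,2,5a,7-tetramethyl-3,7-bis[(triethylsilyl)oxy]decahydro-1-benzoxepin-6-yl]ethan-1-ol
Conditions: H2 (1 atm), Pd(OH)2/C, EtOAc, rt
Reagents that add atoms: none
Why: Hydrogenolysis of the benzyl ether in a non-protic solvent leaves both silyl ethers and touches no stereocentre.

Step 9
Reactants: 12 2-[(3R,5aR,6R,7S,9aR)-2,2,5a,7-tetramethyl-3,7-bis[(triethylsilyl)oxy]decahydro-1-benzoxepin-6-yl]ethan-1-ol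
Product: 13 (3R,5aR,6R,7S,9aR)-6-(2-iodoethyl)-2,2,5a,7-tetramethyl-3,7-bis[(triethylsilyl)oxy]decahydro-1-benzoxepine
Conditions: I2, PPh3, imidazole, CH2Cl2, 0 °C → rt
Reagents that add atoms: iodine, [I][I]
Why: Appel-type iodination converts the primary alcohol into the iodide by SN2 at an achiral carbon under buffered conditions that spare the silyl ethers.

**Fragment B (steps 10–20)**

Step 10
Reactants: 14 (R)-(−)-linalool, (3R)-3,7-dimethylocta-1,6-dien-3-ol
Product: 15 (1R)-1-methylcyclopent-2-en-1-ol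
Conditions: second-generation Grubbs catalyst, RuCl2(=CHPh)(PCy3)(H2IMes) (0.5 mol%), CH2Cl2, rt → 40 °C
Reagents that add atoms: none
Why: RCM of the 1,6-diene with loss of isobutene; the carbinol carbon is not involved, so its R configuration is carried into the ring.

Step 11
Reactants: 15 (1R)-1-methylcyclopent-2-en-1-ol
Product: 16 (1S,2R,5S)-2-methyl-6-oxabicyclo[3.1.0]hexan-2-ol (epoxide cis to OH)
Conditions: VO(acac)2 (2 mol%), t-BuOOH, CH2Cl2, 0 °C → rt
Reagents that add atoms: tert-butyl hydroperoxide, CC(C)(C)OO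
Why: Hydroxyl-directed vanadium-catalysed epoxidation delivers oxygen to the alkene face syn to the tertiary OH, which sets both epoxide carbons relative to the linalool centre.

Step 12
Reactants: 16 (1S,2R,5S)-2-methyl-6-oxabicyclo[3.1.0]hexan-2-ol
Product: 17 triethyl{[(1S,2R,5S)-2-methyl-6-oxabicyclo[3.1.0]hexan-2-yl]oxy}silane
Conditions: Et3SiOTf, 2,6-lutidine, CH2Cl2, −78 °C
Reagents that add atoms: triethylsilyl trifluoromethanesulfonate, CC[Si](CC)(CC)OS(=O)(=O)C(F)(F)F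
Why: Low-temperature silylation protects the tertiary alcohol without opening the epoxide and makes the neighbouring epoxide carbon even less accessible for step 13.

Step 13
Reactants: 17 triethyl{[(1S,2R,5S)-2-methyl-6-oxabicyclo[3.1.0]hexan-2-yl]oxy}silane; 18 isobutyronitrile
Product: 20 2-[(1S,2S,3R)-2-hydroxy-3-methyl-3-[(triethylsilyl)oxy]cyclopentyl]-2-methylpropanenitrile, via lithiated isobutyronitrile 19 (not isolated)
Conditions: 18, LiN(i-Pr)2, THF, −78 °C; then 17, −78 °C → 40 °C; then H2O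
Reagents that add atoms: lithium diisopropylamide, [Li]N(C(C)C)C(C)C (lithium only in 19)
Why: SN2 epoxide opening by an α-lithio nitrile at the epoxide carbon remote from the quaternary silyloxy carbon; backside attack places the cyanoisopropyl group trans to both oxygens (C-1 S) and builds the gem-dimethyl quaternary carbon.

Step 14
Reactants: 20 2-[(1S,2S,3R)-2-hydroxy-3-methyl-3-[(triethylsilyl)oxy]cyclopentyl]-2-methylpropanenitrile
Product: 21 2-methyl-2-[(1S,3R)-3-methyl-2-oxo-3-[(triethylsilyl)oxy]cyclopentyl]propanenitrile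
Conditions: Dess–Martin periodinane, NaHCO3, CH2Cl2, rt
Reagents that add atoms: none
Why: Dess–Martin oxidation of the secondary alcohol is non-basic, so the α-stereocentre carrying the cyanoisopropyl group is not epimerised.

Step 15
Reactants: 21 2-methyl-2-[(1S,3R)-3-methyl-2-oxo-3-[(triethylsilyl)oxy]cyclopentyl]propanenitrile
Product: 22 2-methyl-2-[(1S,3R)-3-methyl-2-methylidene-3-[(triethylsilyl)oxy]cyclopentyl]propanenitrile
Conditions: Zn, CH2Br2, TiCl4, THF/CH2Cl2, 0 °C → rt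
Reagents that add atoms: dibromomethane, BrCBr
Why: Takai–Lombardo methylenation uses a non-basic zinc–titanium carbenoid that reaches hindered ketones, spares the nitrile and does not epimerise the α-stereocentre.

Step 16
Reactants: 22 2-methyl-2-[(1S,3R)-3-methyl-2-methylidene-3-[(triethylsilyl)oxy]cyclopentyl]propanenitrile; 23 vinyl bromide
Product: 25 2-methyl-2-[(1R,2R,3R)-3-methyl-2-(prop-2-en-1-yl)-3-[(triethylsilyl)oxy]cyclopentyl]propanenitrile, via B-alkyl-9-BBN 24 (not isolated)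
Conditions: 9-BBN, THF, rt → 60 °C; then 23, Pd(dppf)Cl2 (5 mol%), aq. K3PO4, DMF, rt → 50 °C
Reagents that add atoms: 9-borabicyclo[3.3.1]nonane, B1C2CCCC1CCC2 (only in 24)
Why: Hydroboration then B-alkyl Suzuki–Miyaura coupling: 9-BBN adds from the face opposite the cyanoisopropyl group, so hydrogen enters there and the new CH2 ends cis to that group (C-2 R), and the primary C–B bond is then coupled with vinyl bromide to give the allyl arm.

Step 17
Reactants: 25 2-methyl-2-[(1R,2R,3R)-3-methyl-2-(prop-2-en-1-yl)-3-[(triethylsilyl)oxy]cyclopentyl]propanenitrile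
Product: 27 2-methyl-2-[(1R,2R,3R)-3-methyl-2-(prop-2-en-1-yl)-3-[(triethylsilyl)oxy]cyclopentyl]propanal, via N-aluminyl aldimine 26 (not isolated)
Conditions: i-Bu2AlH, toluene, −78 → −20 °C; then aq. Rochelle salt, rt
Reagents that add atoms: diisobutylaluminium hydride, CC(C)C[AlH]CC(C)C (only in 26); water, O
Why: Partial reduction of the nitrile stops at the N-aluminyl aldimine, which is hydrolysed to the aldehyde on work-up; no stereocentre is affected.

Step 18
Reactants: 27 2-methyl-2-[(1R,2R,3R)-3-methyl-2-(prop-2-en-1-yl)-3-[(triethylsilyl)oxy]cyclopentyl]propanal; 28 isopropenylmagnesium bromide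
Product: 29 2,4-dimethyl-4-[(1R,2R,3R)-3-methyl-2-(prop-2-en-1-yl)-3-[(triethylsilyl)oxy]cyclopentyl]pent-1-en-3-ol (C-3 epimers)
Conditions: 28, THF, −78 → 0 °C; then H2O
Reagents that add atoms: none
Why: Grignard addition to the non-enolisable aldehyde installs the second RCM alkene; the new carbinol centre is a mixture that is oxidised away in step 20.

Step 19
Reactants: 29 2,4-dimethyl-4-[(1R,2R,3R)-3-methyl-2-(prop-2-en-1-yl)-3-[(triethylsilyl)oxy]cyclopentyl]pent-1-en-3-ol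
Product: 30 (1R,3aR,8aR)-1,4,4,6-tetramethyl-1-[(triethylsilyl)oxy]-1,2,3,3a,4,5,8,8a-octahydroazulen-5-ol (C-5 epimers)
Conditions: second-generation Grubbs catalyst (5–10 mol%), CH2Cl2 (0.005 M), 40 °C
Reagents that add atoms: none
Why: RCM: the cis-1,2 arrangement of the allyl and isopropenyl carbinol arms lets the ruthenium alkylidene formed at the terminal allyl alkene close the trisubstituted cycloheptene with loss of ethene, which locks the cis ring fusion already present; no new stereocentre is formed.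

Step 20
Reactants: 30 (1R,3aR,8aR)-1,4,4,6-tetramethyl-1-[(triethylsilyl)oxy]-1,2,3,3a,4,5,8,8a-octahydroazulen-5-ol
Product: 31 (1R,3aR,8aR)-1,4,4,6-tetramethyl-1-[(triethylsilyl)oxy]-2,3,3a,4,8,8a-hexahydroazulen-5(1H)-one
Conditions: Dess–Martin periodinane, NaHCO3, CH2Cl2, rt
Reagents that add atoms: none
Why: Dess–Martin oxidation of the allylic alcohol converges both epimers on one enone without touching the ring-fusion centres.

**Union and end game (steps 21–23)**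

Step 21
Reactants: 13 (3R,5aR,6R,7S,9aR)-6-(2-iodoethyl)-2,2,5a,7-tetramethyl-3,7-bis[(triethylsilyl)oxy]decahydro-1-benzoxepine; 31 (1R,3aR,8aR)-1,4,4,6-tetramethyl-1-[(triethylsilyl)oxy]-2,3,3a,4,8,8a-hexahydroazulen-5(1H)-one
Product: 34 (1R,3aR,8aR)-5-{2-[(3R,5aR,6R,7S,9aR)-2,2,5a,7-tetramethyl-3,7-bis[(triethylsilyl)oxy]decahydro-1-benzoxepin-6-yl]ethyl}-1,4,4,6-tetramethyl-1-[(triethylsilyl)oxy]-1,2,3,3a,4,5,8,8a-octahydroazulen-5-ol (C-5 epimers), via alkyllithium 32 (not isolated), via alkylcerium dichloride 33 (not isolated)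
Conditions: 13 (1.3 equiv), t-BuLi (2.6 equiv), Et2O/pentane, −78 °C; CeCl3, THF, −78 °C; then 31, −78 → −40 °C; then H2O
Reagents that add atoms: tert-butyllithium, [Li]C(C)(C)C (lithium only in 32); cerium trichloride, Cl[Ce](Cl)Cl (only in 33)
Why: Iodine–lithium exchange, transmetalation to cerium and 1,2-addition: the weakly basic organocerium adds to the hindered enone carbonyl instead of deprotonating or adding in a conjugate sense, and the new carbinol centre is lost in step 22.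

Step 22
Reactants: 34 (1R,3aR,8aR)-5-{2-[(3R,5aR,6R,7S,9aR)-2,2,5a,7-tetramethyl-3,7-bis[(triethylsilyl)oxy]decahydro-1-benzoxepin-6-yl]ethyl}-1,4,4,6-tetramethyl-1-[(triethylsilyl)oxy]-1,2,3,3a,4,5,8,8a-octahydroazulen-5-ol
Product: 35 (3R,3aR,8aR)-7-{2-[(3R,5aR,6R,7S,9aR)-2,2,5a,7-tetramethyl-3,7-bis[(triethylsilyl)oxy]decahydro-1-benzoxepin-6-yl]ethyl}-3,6,8,8-tetramethyl-3-[(triethylsilyl)oxy]-2,3,3a,4,8,8a-hexahydroazulen-5(1H)-one
Conditions: pyridinium chlorochromate, [C5H5NH][CrO3Cl], 4 Å molecular sieves, CH2Cl2, rt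
Reagents that add atoms: pyridinium chlorochromate, [O-][Cr](=O)(=O)Cl.c1cc[nH+]cc1
Why: Dauben–Michno oxidative 1,3-transposition: the tertiary allylic chromate ester undergoes a [3,3] shift to the secondary allylic chromate, which is oxidised to the tetrasubstituted enone, and the mixed carbinol centre disappears.

Step 23
Reactants: 35 (3R,3aR,8aR)-7-{2-[(3R,5aR,6R,7S,9aR)-2,2,5a,7-tetramethyl-3,7-bis[(triethylsilyl)oxy]decahydro-1-benzoxepin-6-yl]ethyl}-3,6,8,8-tetramethyl-3-[(triethylsilyl)oxy]-2,3,3a,4,8,8a-hexahydroazulen-5(1H)-one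
Product: 36 (3R,3aR,8aR)-7-{2-[(3R,5aR,6R,7S,9aR)-3,7-dihydroxy-2,2,5a,7-tetramethyldecahydro-1-benzoxepin-6-yl]ethyl}-3-hydroxy-3,6,8,8-tetramethyl-2,3,3a,4,8,8a-hexahydroazulen-5(1H)-one (CNP0397160.1)
Conditions: HF·pyridine, pyridine/THF, 0 °C → rt
Reagents that add atoms: none
Why: Buffered fluoride desilylation removes all three triethylsilyl ethers without dehydrating the tertiary alcohols or touching the enone.

**Compound list**

1 | dimethyl (2-oxopropyl)phosphonate | CC(=O)CP(=O)(OC)OC | starting material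
2 | geranyl bromide | CC(C)=CCC/C(C)=C/CBr | starting material
3 | sodium lithium 1,3-dianion of 1 | [Na+].[Li+].[CH2-]C(=O)[CH-]P(=O)(OC)OC | intermediate
4 | dimethyl [(5E)-6,10-dimethyl-2-oxoundeca-5,9-dien-1-yl]phosphonate | CC(C)=CCC/C(C)=C/CCC(=O)CP(=O)(OC)OC | intermediate
5 | (benzyloxy)acetaldehyde | O=CCOCc1ccccc1 | starting material
6 | (2E,7E)-1-(benzyloxy)-8,12-dimethyltrideca-2,7,11-trien-4-one | CC(C)=CCC/C(C)=C/CCC(=O)/C=C/COCc1ccccc1 | intermediate
7 | (2E)-1-(benzyloxy)-6-[(2R,3R)-3-{2-[(2R)-3,3-dimethyloxiran-2-yl]ethyl}-3-methyloxiran-2-yl]hex-2-en-4-one | CC1(C)O[C@@H]1CC[C@@]2(C)O[C@@H]2CCC(=O)/C=C/COCc3ccccc3 | intermediate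
8 | (Z)-triethylsilyl enol ether of the saturated ketone from 7 | CC1(C)O[C@@H]1CC[C@@]2(C)O[C@@H]2CC/C(O[Si](CC)(CC)CC)=C/CCOCc3ccccc3 | intermediate
9 | (3R,5aR,6R,9aR)-6-[2-(benzyloxy)ethyl]-2,2,5a-trimethyl-3-[(triethylsilyl)oxy]octahydro-1-benzoxepin-7(2H)-one | c1ccccc1COCC[C@@H]1[C@@]2(C)CC[C@@H](O[Si](CC)(CC)CC)C(C)(C)O[C@@H]2CCC1=O | intermediate
10 | (3R,5aR,6R,7S,9aR)-6-[2-(benzyloxy)ethyl]-2,2,5a,7-tetramethyl-3-[(triethylsilyl)oxy]decahydro-1-benzoxepin-7-ol | c1ccccc1COCC[C@@H]1[C@@]2(C)CC[C@@H](O[Si](CC)(CC)CC)C(C)(C)O[C@@H]2CC[C@]1(C)O | intermediate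
11 | 3,7-bis(triethylsilyl) ether of the benzyl-protected diol | c1ccccc1COCC[C@@H]1[C@@]2(C)CC[C@@H](O[Si](CC)(CC)CC)C(C)(C)O[C@@H]2CC[C@]1(C)O[Si](CC)(CC)CC | intermediate
12 | 2-[(3R,5aR,6R,7S,9aR)-2,2,5a,7-tetramethyl-3,7-bis[(triethylsilyl)oxy]decahydro-1-benzoxepin-6-yl]ethan-1-ol | OCC[C@@H]1[C@@]2(C)CC[C@@H](O[Si](CC)(CC)CC)C(C)(C)O[C@@H]2CC[C@]1(C)O[Si](CC)(CC)CC | intermediate
13 | (3R,5aR,6R,7S,9aR)-6-(2-iodoethyl)-2,2,5a,7-tetramethyl-3,7-bis[(triethylsilyl)oxy]decahydro-1-benzoxepine | ICC[C@@H]1[C@@]2(C)CC[C@@H](O[Si](CC)(CC)CC)C(C)(C)O[C@@H]2CC[C@]1(C)O[Si](CC)(CC)CC | intermediate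
14 | (R)-(−)-linalool | C=C[C@](C)(O)CCC=C(C)C | starting material
15 | (1R)-1-methylcyclopent-2-en-1-ol | C[C@]1(O)C=CCC1 | intermediate
16 | (1S,2R,5S)-2-methyl-6-oxabicyclo[3.1.0]hexan-2-ol | C[C@@]1(O)CC[C@@H]2O[C@H]12 | intermediate
17 | triethyl{[(1S,2R,5S)-2-methyl-6-oxabicyclo[3.1.0]hexan-2-yl]oxy}silane | C[C@@]1(O[Si](CC)(CC)CC)CC[C@@H]2O[C@H]12 | intermediate
18 | isobutyronitrile | CC(C)C#N | starting material
19 | 2-lithio-2-methylpropanenitrile | [Li]C(C)(C)C#N | intermediate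
20 | 2-[(1S,2S,3R)-2-hydroxy-3-methyl-3-[(triethylsilyl)oxy]cyclopentyl]-2-methylpropanenitrile | N#CC(C)(C)[C@@H]1CC[C@@](C)(O[Si](CC)(CC)CC)[C@H]1O | intermediate
21 | 2-methyl-2-[(1S,3R)-3-methyl-2-oxo-3-[(triethylsilyl)oxy]cyclopentyl]propanenitrile | N#CC(C)(C)[C@@H]1CC[C@@](C)(O[Si](CC)(CC)CC)C1=O | intermediate
22 | 2-methyl-2-[(1S,3R)-3-methyl-2-methylidene-3-[(triethylsilyl)oxy]cyclopentyl]propanenitrile | N#CC(C)(C)[C@@H]1CC[C@@](C)(O[Si](CC)(CC)CC)C1=C | intermediate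
23 | vinyl bromide | C=CBr | starting material
24 | B-alkyl-9-BBN adduct of 22 (boron on the new CH2, cis to the cyanoisopropyl group) | N#CC(C)(C)[C@@H]1CC[C@@](C)(O[Si](CC)(CC)CC)[C@@H]1CB1C2CCCC1CCC2 | intermediate
25 | 2-methyl-2-[(1R,2R,3R)-3-methyl-2-(prop-2-en-1-yl)-3-[(triethylsilyl)oxy]cyclopentyl]propanenitrile | N#CC(C)(C)[C@@H]1CC[C@@](C)(O[Si](CC)(CC)CC)[C@@H]1CC=C | intermediate
26 | N-(diisobutylaluminyl) aldimine of 27 | CC(C)C[Al](CC(C)C)N=CC(C)(C)[C@@H]1CC[C@@](C)(O[Si](CC)(CC)CC)[C@@H]1CC=C | intermediate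
27 | 2-methyl-2-[(1R,2R,3R)-3-methyl-2-(prop-2-en-1-yl)-3-[(triethylsilyl)oxy]cyclopentyl]propanal | O=CC(C)(C)[C@@H]1CC[C@@](C)(O[Si](CC)(CC)CC)[C@@H]1CC=C | intermediate
28 | isopropenylmagnesium bromide | C=C(C)[Mg]Br | starting material
29 | 2,4-dimethyl-4-[(1R,2R,3R)-3-methyl-2-(prop-2-en-1-yl)-3-[(triethylsilyl)oxy]cyclopentyl]pent-1-en-3-ol (C-3 epimers) | C=C(C)C(O)C(C)(C)[C@@H]1CC[C@@](C)(O[Si](CC)(CC)CC)[C@@H]1CC=C | intermediate
30 | (1R,3aR,8aR)-1,4,4,6-tetramethyl-1-[(triethylsilyl)oxy]-1,2,3,3a,4,5,8,8a-octahydroazulen-5-ol (C-5 epimers) | OC1C(C)(C)[C@@H]2CC[C@@](C)(O[Si](CC)(CC)CC)[C@@H]2CC=C1C | intermediate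
31 | (1R,3aR,8aR)-1,4,4,6-tetramethyl-1-[(triethylsilyl)oxy]-2,3,3a,4,8,8a-hexahydroazulen-5(1H)-one | O=C1C(C)(C)[C@@H]2CC[C@@](C)(O[Si](CC)(CC)CC)[C@@H]2CC=C1C | intermediate
32 | alkyllithium from 13 | [Li]CC[C@@H]1[C@@]2(C)CC[C@@H](O[Si](CC)(CC)CC)C(C)(C)O[C@@H]2CC[C@]1(C)O[Si](CC)(CC)CC | intermediate
33 | alkylcerium dichloride from 32 | Cl[Ce](Cl)CC[C@@H]1[C@@]2(C)CC[C@@H](O[Si](CC)(CC)CC)C(C)(C)O[C@@H]2CC[C@]1(C)O[Si](CC)(CC)CC | intermediate
34 | tris(triethylsilyl)-protected tertiary allylic alcohol (C-5 epimers) | OC1(CC[C@@H]2[C@@]3(C)CC[C@@H](O[Si](CC)(CC)CC)C(C)(C)O[C@@H]3CC[C@]2(C)O[Si](CC)(CC)CC)C(C)(C)[C@@H]4CC[C@@](C)(O[Si](CC)(CC)CC)[C@@H]4CC=C1C | intermediate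
35 | tris(triethylsilyl) ether of the target | CC1=C(CC[C@@H]2[C@@]3(C)CC[C@@H](O[Si](CC)(CC)CC)C(C)(C)O[C@@H]3CC[C@]2(C)O[Si](CC)(CC)CC)C(C)(C)[C@@H]2CC[C@@](C)(O[Si](CC)(CC)CC)[C@@H]2CC1=O | intermediate
36 | CNP0397160.1 | CC1=C(CC[C@@H]2[C@@]3(C)CC[C@@H](O)C(C)(C)O[C@@H]3CC[C@]2(C)O)C(C)(C)[C@@H]2CC[C@@](C)(O)[C@@H]2CC1=O | target

**Totals**

Total step count: 23 (fragment A 9 steps, fragment B 11 steps, 3 after the union).
Longest linear sequence: 14 steps (14 → 36, steps 10–20 and 21–23).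

**Three steps most likely to fail, each with a fallback**

Step 5 (epoxonium cascade). The enol silane may hydrolyse, or the internal epoxide may react first. The fallback sets out from 8 and comes back at 9. MeLi cleaves the Si–O bond of 8 and the lithium enolate is trapped with PhNTf2 as the (Z)-enol triflate F1. Kumada coupling with Me3SiCH2MgCl and Pd(PPh3)4 gives the allylsilane F2. A Me3SiOTf-catalysed cascade ended by the more robust allylsilane, followed by K2CO3/MeOH, gives the exocyclic methylene alcohol F3. Et3SiOTf/2,6-lutidine gives the silyl ether F4, and ozonolysis (O3, then PPh3) gives 9.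

Step 19 (RCM to the cycloheptene). A 1,1-disubstituted alkene next to a quaternary carbon may close slowly. The fallback sets out from 27 and comes back at 31, closing the ring by an intramolecular aldol condensation instead. EtMgBr gives the ethyl carbinol F5 and Dess–Martin oxidation gives the ethyl ketone F6. Ozonolysis of the allyl group (O3, then PPh3) gives the keto aldehyde F7. KOH/MeOH then condenses the only enolisable carbon of the ketone onto the aldehyde and dehydrates to 31.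

Step 21 (addition to the hindered enone). The carbonyl lies between a quaternary carbon and a substituted alkene, and silyl migration in the organometallic may compete. The fallback sets out from 27 and 13 (as alkyllithium 32) and comes back at 34; the union is moved before the ring closure. Addition of 32 to the unhindered aldehyde 27 gives the secondary carbinol F8, and Dess–Martin oxidation gives the ketone F9. The small nucleophile 28 with CeCl3 gives the tertiary dienol F10, and RCM with the second-generation Grubbs catalyst closes the seven-membered ring to 34.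

**Further compounds**

F1 | step 5 | (3Z)-6-(benzyloxy)-1-[(2R,3R)-3-{2-[(2R)-3,3-dimethyloxiran-2-yl]ethyl}-3-methyloxiran-2-yl]hex-3-en-3-yl trifluoromethanesulfonate | CC1(C)O[C@@H]1CC[C@@]2(C)O[C@@H]2CC/C(OS(=O)(=O)C(F)(F)F)=C/CCOCc3ccccc3
F2 | step 5 | {(2Z)-5-(benzyloxy)-2-{2-[(2R,3R)-3-{2-[(2R)-3,3-dimethyloxiran-2-yl]ethyl}-3-methyloxiran-2-yl]ethyl}pent-2-en-1-yl}trimethylsilane | CC1(C)O[C@@H]1CC[C@@]2(C)O[C@@H]2CC/C(C[Si](C)(C)C)=C/CCOCc3ccccc3
F3 | step 5 | (3R,5aR,6S,9aR)-6-[2-(benzyloxy)ethyl]-2,2,5a-trimethyl-7-methylidenedecahydro-1-benzoxepin-3-ol | c1ccccc1COCC[C@@H]1[C@@]2(C)CC[C@@H](O)C(C)(C)O[C@@H]2CCC1=C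
F4 | step 5 | triethyl{[(3R,5aR,6S,9aR)-6-[2-(benzyloxy)ethyl]-2,2,5a-trimethyl-7-methylidenedecahydro-1-benzoxepin-3-yl]oxy}silane | c1ccccc1COCC[C@@H]1[C@@]2(C)CC[C@@H](O[Si](CC)(CC)CC)C(C)(C)O[C@@H]2CCC1=C
F5 | step 19 | 2-methyl-2-[(1R,2R,3R)-3-methyl-2-(prop-2-en-1-yl)-3-[(triethylsilyl)oxy]cyclopentyl]pentan-3-ol (C-3 epimers) | CCC(O)C(C)(C)[C@@H]1CC[C@@](C)(O[Si](CC)(CC)CC)[C@@H]1CC=C
F6 | step 19 | 2-methyl-2-[(1R,2R,3R)-3-methyl-2-(prop-2-en-1-yl)-3-[(triethylsilyl)oxy]cyclopentyl]pentan-3-one | CCC(=O)C(C)(C)[C@@H]1CC[C@@](C)(O[Si](CC)(CC)CC)[C@@H]1CC=C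
F7 | step 19 | [(1R,2R,5R)-2-methyl-5-(2-methyl-3-oxopentan-2-yl)-2-[(triethylsilyl)oxy]cyclopentyl]acetaldehyde | CCC(=O)C(C)(C)[C@@H]1CC[C@@](C)(O[Si](CC)(CC)CC)[C@@H]1CC=O
F8 | step 21 | 5-[(3R,5aR,6R,7S,9aR)-2,2,5a,7-tetramethyl-3,7-bis[(triethylsilyl)oxy]decahydro-1-benzoxepin-6-yl]-2-methyl-2-[(1R,2R,3R)-3-methyl-2-(prop-2-en-1-yl)-3-[(triethylsilyl)oxy]cyclopentyl]pentan-3-ol (C-3 epimers) | OC(CC[C@@H]1[C@@]2(C)CC[C@@H](O[Si](CC)(CC)CC)C(C)(C)O[C@@H]2CC[C@]1(C)O[Si](CC)(CC)CC)C(C)(C)[C@@H]1CC[C@@](C)(O[Si](CC)(CC)CC)[C@@H]1CC=C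
F9 | step 21 | 5-[(3R,5aR,6R,7S,9aR)-2,2,5a,7-tetramethyl-3,7-bis[(triethylsilyl)oxy]decahydro-1-benzoxepin-6-yl]-2-methyl-2-[(1R,2R,3R)-3-methyl-2-(prop-2-en-1-yl)-3-[(triethylsilyl)oxy]cyclopentyl]pentan-3-one | O=C(CC[C@@H]1[C@@]2(C)CC[C@@H](O[Si](CC)(CC)CC)C(C)(C)O[C@@H]2CC[C@]1(C)O[Si](CC)(CC)CC)C(C)(C)[C@@H]1CC[C@@](C)(O[Si](CC)(CC)CC)[C@@H]1CC=C
F10 | step 21 | 3-{2-[(3R,5aR,6R,7S,9aR)-2,2,5a,7-tetramethyl-3,7-bis[(triethylsilyl)oxy]decahydro-1-benzoxepin-6-yl]ethyl}-2,4-dimethyl-4-[(1R,2R,3R)-3-methyl-2-(prop-2-en-1-yl)-3-[(triethylsilyl)oxy]cyclopentyl]pent-1-en-3-ol (C-3 epimers) | C=C(C)C(O)(CC[C@@H]1[C@@]2(C)CC[C@@H](O[Si](CC)(CC)CC)C(C)(C)O[C@@H]2CC[C@]1(C)O[Si](CC)(CC)CC)C(C)(C)[C@@H]1CC[C@@](C)(O[Si](CC)(CC)CC)[C@@H]1CC=C
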